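## The problem

Schizolaenone C (23) is a 5,7,3′,5′-tetrahydroxyflavanone. Its phloroglucinol-type ring A is fused through C4a–C8a to the dihydropyranone ring C, the resorcinol-type ring B sits on C2, and an (E)-geranyl chain occupies C6 between the C5 and C7 hydroxyls. The only stereocentre is C2 (S). With no second centre to relay from, it must be set by a catalyst. Once ring C exists it is fragile, because the O1–C2 bond lies β to the C4 carbonyl and opens by retro-oxa-Michael reaction to the achiral 2′-hydroxychalcone in base and, more slowly, in hot acid. The geranyl chain must end at C6 and not at C8; the two positions differ only in which ring-A oxygen becomes O1, so ring A has to be differentiated before ring C is closed. The chain rules out hydrogenolysis, ozonolysis and strong acids, since its trisubstituted alkenes add the flanking C5 and C7 phenols to give chromans, and four phenols must be carried masked and freed at the end. The enabling feature is the substitution at C2: it bears O1, ring B, a hydrogen and C3, which is the pattern of a branched 1-arylallyl aryl ether if C3 is the inner carbon of a vinyl group. Such ethers are the products of iridium-catalysed allylic substitution of a cinnamyl electrophile by a phenoxide, with the stereocentre set at the benzylic carbon. O1 sits on C8a para to C6, so a ring-A phenol whose single free hydroxyl is para to the geranyl group gives the 6-isomer by construction.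

## Retrosynthesis

**23 back to 21.** The last operation should only unmask functional groups. All four phenols are carried as methoxymethyl (MOM) ethers, because on ring A the same groups serve as directing groups for lithiation. C4 is carried as the silyl enol ether 21, a 4-silyloxy-2H-chromene that cannot open to a chalcone. Methanolic acid should convert 21 through the tetrakis-MOM flavanone 22 into 23 without any basic step that could racemise C2.

**21 back to 18 (C3–C4).** Ring C is opened at C3=C4 of 21, giving the diene 20, in which a vinyl group on C2 faces the silyl enol ether of an aryl methyl ketone. Closing ring C by C3–C4 metathesis leaves every bond at C2 untouched. The neighbouring options are worse: O1–C2 closure by oxa-Michael addition forms the stereocentre reversibly, and C4–C4a acylation needs acids that the MOM ethers and the geranyl chain would not survive. The enol ether 20 comes from ketone 18 by enolate silylation. The forward reaction needs a ruthenium alkylidene that engages a 1,1-disubstituted electron-rich alkene while ignoring the trisubstituted alkenes of the side chain.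

**18 back to 11 and 16 (O1–C2, the key cut).** Cutting O1–C2 of the branched ether 18 gives the ortho-hydroxyacetophenone 11, used as its sodium salt 17, and the linear cinnamyl carbonate 16. This is the only cut that creates the stereocentre in a convergent, irreversible intermolecular step and fixes the 6-geranyl regiochemistry at the same time, since 11 has one free hydroxyl and it is para to the geranyl group. Both partners are achiral and simple. The forward reaction must deliver the branched rather than the linear ether, with one face of the allyl unit selected, from an aryloxide that is chelated to its ortho acetyl group.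

**11 back to 8 (the acetyl group).** Friedel–Crafts or Fries acylation is incompatible with MOM ethers and the geranyl chain. The C–C bond ortho to the free phenol is therefore made by magnesium-mediated ortho-formylation of phenol 8 to aldehyde 9, followed by methyl Grignard addition to carbinol 10 and benzylic oxidation to 11. In 8 the para position is blocked and the two ortho positions are equivalent, so only one acetophenone can result.

**8 back to 1 and 4 (the geranyl group).** The C6–C1″ bond is cut to geranyl bromide 4 and an aryl anion. In the silyl ether 3 the only C–H flanked by two MOM ethers is the one para to the bulky, non-directing TIPS ether, so lithiation to 5, transmetalation to the arylcopper 6 and allylic substitution give 7; fluoride then releases 8. Compound 3 comes from phloroglucinol 1 by bis-MOM protection to 2 and silylation. The single statistical step is placed first, on the cheapest material.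

**16 back to 12.** The carbonate is cut at the acyl oxygen to the cinnamyl alcohol 15. This comes from the ester 14 by 1,2-reduction, the ester from aldehyde 13 by Horner–Wadsworth–Emmons olefination, and 13 from 3,5-dihydroxybenzaldehyde 12 by MOM protection. The E alkene and the primary carbonate are what the iridium catalyst requires.

## Roads not taken

**Alternative 1:** Ring A would be built last by cutting C4a–C5. An enantioenriched 2-aryl-2,3-dihydropyran-4-one carrying a geranylated β-keto ester side chain on the enol ether carbon (A2) would be enolised softly with MgBr2·OEt2 and a tertiary amine. The pyranone α-carbon would then attack the terminal ester in a Claisen cyclisation, and loss of methanol and tautomerisation would give the 3′,5′-bis-MOM flavanone A1.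
- Merits: the ring-A hydroxyls appear unprotected, and the geranyl group is locked at C6 because it sits on the carbon between the ketone and the ester. On these two points it is at least as good as the chosen plan.
- Weak points: A2 is a sensitive tricarbonyl compound whose chiral dihydropyranone has to be made by a separate asymmetric reaction and then elaborated. Under the enolising conditions its C2–O bond is β to a carbonyl and can open and reclose, which threatens the stereocentre. Aldol and O-acylation modes compete with the desired Claisen closure. A1 still needs acid to remove the ring-B MOM ethers with the geranylated phloroglucinol already free.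
- Comparison: the chosen plan needs more protecting-group steps on ring A. Against this it sets simple aromatic fragments and forms C2 in a step after which no enolisable ring C exists until the final acid treatment.

**Alternative 2:** The geranyl chain would be attached last by cutting C6–C1″. The (2S)-6-iodo-5-hydroxyflavanone triacetate A4 would be coupled with geranyltributylstannane A5 using Pd(PPh3)4 (zerovalent palladium) in a Stille reaction to give the triacetate A3.
- Merits: this is the most convergent plan. The geranyl chain never sees the earlier steps, and other prenyl chains could be attached to the same core. On these points it is better than the chosen plan.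
- Weak points: the 6/8 problem is only moved to the iodination of a 5,7-dioxygenated flavanone, where both positions are activated and mixtures or bis-iodination are likely. Allylstannane couplings pass through allylpalladium species that can leak to the branched (linalyl) isomer and to the Z (neryl) isomer. The C2 stereocentre still has to come from a separate asymmetric flavanone synthesis. The acetates of A3 must be removed with base or a nucleophile, the conditions under which flavanones open to chalcones and racemise.
- Comparison: the chosen plan has a longer linear sequence and a final acid step with the geranyl chain present. Against this it fixes the regiochemistry by symmetry and sets C2 within the route.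

**Alternative 3:** Ring C would be closed at O1–C8a. The (S)-configured secondary benzylic alcohol of the aryl triflate A7 would be coupled intramolecularly with the triflate carbon by a catalyst formed from Pd2(dba)3 and a bulky biaryl di-tert-butylphosphine, with retention at C2, to give the 4-silyloxyflavan A6 as C4 epimers.
- Merits: the C–O bond is formed irreversibly on the aryl side, and C2 can be set beforehand by a well-established asymmetric carbonyl reduction or aldol reaction. Its enantiocontrol is arguably more predictable than iridium catalysis with a chelated aryloxide.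
- Weak points: C4 must be carried as a protected alcohol, so desilylation and oxidation are added before the MOM removal. β-Hydride elimination of the secondary palladium alkoxide to the aryl ketone is the classic competing path. The triflate must sit on the oxygen para to the geranyl group, so the ring-A differentiation needed in the chosen plan is needed here too, with no saving. A7 itself requires an aryl–C4 bond formation and an asymmetric step.
- Comparison: the chosen plan offers a shorter sequence, no redox detour at C4, and formation of the stereocentre in the fragment-joining step.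

Key step: step 12

Assumption: the (Sa,S,S) phosphoramidite is taken to give the (S)-ether, following the usual sense of induction of this ligand family with heteroatom nucleophiles and cinnamyl carbonates; if the correlation is reversed for this aryloxide, the (Ra,R,R) ligand is used instead.

Geranyl denotes (2E)-3,7-dimethylocta-2,6-dien-1-yl; MOM denotes methoxymethyl.

## Route

Step 1
Reactants: 1 phloroglucinol (benzene-1,3,5-triol)
Product: 2 3,5-bis(methoxymethoxy)phenol
Conditions: MOMCl (2 equiv), i-Pr2NEt, DMF, 0 °C → rt
Reagents that add atoms: chloromethyl methyl ether, COCCl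
Why: Base-mediated O-alkylation of the phenol; the symmetrical triol can give only one bis-ether, which is separated from the mono- and tris-ethers of this statistical protection, the mono-ether being recycled. The MOM groups are later the directing groups for lithiation.

Step 2
Reactants: 2 3,5-bis(methoxymethoxy)phenol
Product: 3 [3,5-bis(methoxymethoxy)phenoxy]tri(propan-2-yl)silane
Conditions: TIPSCl, imidazole, DMF, rt
Reagents that add atoms: chlorotri(propan-2-yl)silane, CC(C)[Si](Cl)(C(C)C)C(C)C
Why: Standard silylation of the remaining phenol. The bulky TIPS ether tolerates n-BuLi, shields its own ortho positions and does not direct metalation, so only the C–H between the two MOM ethers is left for step 3.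

Step 3
Reactants: 3 [3,5-bis(methoxymethoxy)phenoxy]tri(propan-2-yl)silane; 4 geranyl bromide [(2E)-1-bromo-3,7-dimethylocta-2,6-diene]
Product: 7 {4-geranyl-3,5-bis(methoxymethoxy)phenoxy}tri(propan-2-yl)silane, via aryllithium 5 (not isolated), via arylcopper 6 (not isolated)
Conditions: n-BuLi, THF, 0 °C; CuI, −40 °C; 4, −40 °C → rt
Reagents that add atoms: none
Why: Directed ortho-metalation at the C–H flanked by two coordinating MOM ethers, transmetalation to copper and allylic substitution of the primary bromide at its α-carbon, which should keep the E geometry and disfavour the branched SN2′ isomer. The arene is symmetrical, so only one regioisomer can form.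

Step 4
Reactants: 7 {4-geranyl-3,5-bis(methoxymethoxy)phenoxy}tri(propan-2-yl)silane
Product: 8 4-geranyl-3,5-bis(methoxymethoxy)phenol
Conditions: Bu4NF, THF, 0 °C
Reagents that add atoms: none
Why: Fluoride cleavage of the aryl silyl ether; MOM ethers and the alkenes are inert to fluoride.

Step 5
Reactants: 8 4-geranyl-3,5-bis(methoxymethoxy)phenol
Product: 9 3-geranyl-6-hydroxy-2,4-bis(methoxymethoxy)benzaldehyde
Conditions: MgCl2, Et3N, (CH2O)n, MeCN, reflux
Reagents that add atoms: paraformaldehyde (as formaldehyde), C=O
Why: Magnesium-mediated ortho-formylation (Casnati–Skattebøl reaction): the magnesium phenoxide delivers formaldehyde to the ortho carbon through a chelate and a second formaldehyde oxidises the hydroxymethyl intermediate to the aldehyde. The para position is blocked and the two ortho positions are equivalent, so a single aldehyde should form under basic conditions that spare the MOM ethers.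

Step 6
Reactants: 9 3-geranyl-6-hydroxy-2,4-bis(methoxymethoxy)benzaldehyde
Product: 10 4-geranyl-2-(1-hydroxyethyl)-3,5-bis(methoxymethoxy)phenol (racemic)
Conditions: MeMgBr (3 equiv), THF, −78 → 0 °C; aq. NH4Cl
Reagents that add atoms: methylmagnesium bromide, C[Mg]Br
Why: Grignard addition to the aldehyde after the first equivalent has deprotonated the phenol. The new carbinol centre is racemic and is removed in step 7; the product is kept away from acid and used crude because ortho-hydroxybenzyl alcohols dehydrate easily.

Step 7
Reactants: 10 4-geranyl-2-(1-hydroxyethyl)-3,5-bis(methoxymethoxy)phenol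
Product: 11 1-[3-geranyl-6-hydroxy-2,4-bis(methoxymethoxy)phenyl]ethanone
Conditions: activated MnO2 (excess), CH2Cl2, rt
Reagents that add atoms: none
Why: Heterogeneous MnO2 oxidation is selective for the benzylic alcohol and leaves the isolated alkenes and MOM ethers alone; the product is stabilised by the phenol–carbonyl hydrogen bond.

Step 8
Reactants: 12 3,5-dihydroxybenzaldehyde
Product: 13 3,5-bis(methoxymethoxy)benzaldehyde
Conditions: MOMCl, i-Pr2NEt, CH2Cl2, 0 °C → rt
Reagents that add atoms: chloromethyl methyl ether, COCCl
Why: Exhaustive O-alkylation of both phenols; the meta MOM ethers are stable to the basic, reducing and organometallic steps that follow.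

Step 9
Reactants: 13 3,5-bis(methoxymethoxy)benzaldehyde
Product: 14 ethyl (2E)-3-[3,5-bis(methoxymethoxy)phenyl]prop-2-enoate
Conditions: (EtO)2P(O)CH2CO2Et, NaH, THF, 0 °C → rt
Reagents that add atoms: triethyl phosphonoacetate, CCOC(=O)CP(=O)(OCC)OCC
Why: Horner–Wadsworth–Emmons olefination of an aromatic aldehyde with a stabilised phosphonate, which should give the E cinnamate.

Step 10
Reactants: 14 ethyl (2E)-3-[3,5-bis(methoxymethoxy)phenyl]prop-2-enoate
Product: 15 (2E)-3-[3,5-bis(methoxymethoxy)phenyl]prop-2-en-1-ol
Conditions: i-Bu2AlH, CH2Cl2, −78 °C; aq. potassium sodium tartrate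
Reagents that add atoms: none
Why: 1,2-Reduction of the unsaturated ester by the aluminium hydride gives the allylic alcohol without touching the alkene or the acetals.

Step 11
Reactants: 15 (2E)-3-[3,5-bis(methoxymethoxy)phenyl]prop-2-en-1-ol
Product: 16 (2E)-3-[3,5-bis(methoxymethoxy)phenyl]prop-2-enyl methyl carbonate
Conditions: ClCO2Me, pyridine, CH2Cl2, 0 °C
Reagents that add atoms: methyl chloroformate, COC(=O)Cl
Why: Acylation of the primary allylic alcohol; the methyl carbonate is the standard leaving group for iridium-catalysed allylic substitution.

Step 12
Reactants: 11 1-[3-geranyl-6-hydroxy-2,4-bis(methoxymethoxy)phenyl]ethanone; 16 (2E)-3-[3,5-bis(methoxymethoxy)phenyl]prop-2-enyl methyl carbonate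
Product: 18 1-{6-[(1S)-1-[3,5-bis(methoxymethoxy)phenyl]prop-2-enyloxy]-3-geranyl-2,4-bis(methoxymethoxy)phenyl}ethanone, via sodium phenolate 17 (not isolated)
Conditions: NaH (1.0 equiv), THF, 0 °C; [Ir(cod)Cl]2 (2 mol %), (Sa,S,S)-O,O′-(1,1′-binaphthyl-2,2′-diyl) N,N-bis(1-phenylethyl)phosphoramidite (4 mol %, pre-activated with n-PrNH2), 16 (1.3 equiv), THF, rt → 40 °C
Reagents that add atoms: none
Why: The cyclometalated iridium phosphoramidite complex (monovalent iridium) adds oxidatively to carbonate 16 with loss of methyl carbonate, which decomposes to carbon dioxide and methoxide, giving an allyl–iridium complex (trivalent iridium); aryloxide 17 then attacks the aryl-bearing allyl terminus from the face opposite the metal to form O1–C2. The closest known reaction type is the iridium-catalysed enantioselective allylic etherification of alkali aryloxides with cinnamyl carbonates to branched aryl allyl ethers. No ring is closed. The new stereocentre, the later C2, is controlled by the chiral ligand, which fixes the face of the allyl ligand that is exposed. The step needs branched over linear attack, which is inherent to iridium with an aryl-substituted allyl unit, O- over C-allylation, and reaction of the aryloxide rather than the released methoxide; the single free hydroxyl of 11 decides which oxygen becomes O1 and hence the 6-geranyl pattern. The sodium salt is used because the aryloxide is ortho-substituted and chelated to its acetyl group, and the reaction is stopped at full conversion at low temperature so that the product is not re-ionised by the catalyst, which would erode the branched selectivity and the enantiomeric purity.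

Step 13
Reactants: 18 1-{6-[(1S)-1-[3,5-bis(methoxymethoxy)phenyl]prop-2-enyloxy]-3-geranyl-2,4-bis(methoxymethoxy)phenyl}ethanone
Product: 20 tert-butyl{[1-(6-{(1S)-1-[3,5-bis(methoxymethoxy)phenyl]prop-2-enyloxy}-3-geranyl-2,4-bis(methoxymethoxy)phenyl)ethenyl]oxy}dimethylsilane, via potassium enolate 19 (not isolated)
Conditions: KN(SiMe3)2, THF, −78 °C; TBSCl, −78 → 0 °C
Reagents that add atoms: tert-butyldimethylsilyl chloride, CC(C)(C)[Si](C)(C)Cl
Why: Kinetic deprotonation of the methyl ketone, whose methyl protons are the only α-protons, followed by O-silylation of the potassium enolate. The basic protocol avoids silyl triflates, which could attack the MOM acetals or ionise the allylic ether, and the C2–H is far less acidic than the ketone methyl group at −78 °C.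

Step 14
Reactants: 20 tert-butyl{[1-(6-{(1S)-1-[3,5-bis(methoxymethoxy)phenyl]prop-2-enyloxy}-3-geranyl-2,4-bis(methoxymethoxy)phenyl)ethenyl]oxy}dimethylsilane
Product: 21 (2S)-2-[3,5-bis(methoxymethoxy)phenyl]-4-(tert-butyldimethylsilyloxy)-6-geranyl-5,7-bis(methoxymethoxy)-2H-chromene
Conditions: second-generation Grubbs catalyst RuCl2(=CHPh)(PCy3)(H2IMes) (10 mol %), 1,4-benzoquinone (10 mol %), degassed toluene (5 mM), 60 °C, dark
Reagents that add atoms: none
Why: Ring-closing metathesis of a silyl enol ether: the catalyst should initiate at the monosubstituted vinyl group and close the six-membered ring onto the 1,1-disubstituted enol ether with loss of ethene, forming C3=C4 without touching any bond at C2. The trisubstituted geranyl alkenes react much more slowly and cannot cyclise because the chain is para to O1; benzoquinone suppresses hydride-mediated alkene migration.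

Step 15
Reactants: 21 (2S)-2-[3,5-bis(methoxymethoxy)phenyl]-4-(tert-butyldimethylsilyloxy)-6-geranyl-5,7-bis(methoxymethoxy)-2H-chromene
Product: 23 schizolaenone C [(2S)-2-(3,5-dihydroxyphenyl)-6-geranyl-5,7-dihydroxychroman-4-one], via tetrakis-MOM flavanone 22 (not isolated)
Conditions: HCl (ca. 2 M), MeOH–THF, 0 → 40 °C
Reagents that add atoms: none
Why: Acid first protonates the silyl enol ether at C3 and releases the C4 ketone, then cleaves the four MOM acetals by transacetalisation to methanol, the type of acidic MOM removal commonly applied to prenylated flavanones. The medium is never basic, so retro-oxa-Michael opening at C2 should be avoided, and temperature and time are kept low to spare the geranyl alkenes.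

## Compound list

1 | phloroglucinol | Oc1cc(O)cc(O)c1 | starting material
2 | 3,5-bis(methoxymethoxy)phenol | COCOc1cc(O)cc(OCOC)c1 | intermediate
3 | [3,5-bis(methoxymethoxy)phenoxy]tri(propan-2-yl)silane | COCOc1cc(O[Si](C(C)C)(C(C)C)C(C)C)cc(OCOC)c1 | intermediate
4 | geranyl bromide, (2E)-1-bromo-3,7-dimethylocta-2,6-diene | CC(C)=CCC/C(C)=C/CBr | starting material
5 | [2,6-bis(methoxymethoxy)-4-(triisopropylsilyloxy)phenyl]lithium | [Li]c1c(OCOC)cc(O[Si](C(C)C)(C(C)C)C(C)C)cc1OCOC | intermediate (not isolated)
6 | [2,6-bis(methoxymethoxy)-4-(triisopropylsilyloxy)phenyl]copper | [Cu]c1c(OCOC)cc(O[Si](C(C)C)(C(C)C)C(C)C)cc1OCOC | intermediate (not isolated)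
7 | {4-geranyl-3,5-bis(methoxymethoxy)phenoxy}tri(propan-2-yl)silane | CC(C)=CCC/C(C)=C/Cc1c(OCOC)cc(O[Si](C(C)C)(C(C)C)C(C)C)cc1OCOC | intermediate
8 | 4-geranyl-3,5-bis(methoxymethoxy)phenol | CC(C)=CCC/C(C)=C/Cc1c(OCOC)cc(O)cc1OCOC | intermediate
9 | 3-geranyl-6-hydroxy-2,4-bis(methoxymethoxy)benzaldehyde | CC(C)=CCC/C(C)=C/Cc1c(OCOC)cc(O)c(C=O)c1OCOC | intermediate
10 | 4-geranyl-2-(1-hydroxyethyl)-3,5-bis(methoxymethoxy)phenol (racemic) | CC(C)=CCC/C(C)=C/Cc1c(OCOC)cc(O)c(C(C)O)c1OCOC | intermediate
11 | 1-[3-geranyl-6-hydroxy-2,4-bis(methoxymethoxy)phenyl]ethanone | CC(C)=CCC/C(C)=C/Cc1c(OCOC)cc(O)c(C(C)=O)c1OCOC | intermediate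
12 | 3,5-dihydroxybenzaldehyde | O=Cc1cc(O)cc(O)c1 | starting material
13 | 3,5-bis(methoxymethoxy)benzaldehyde | COCOc1cc(C=O)cc(OCOC)c1 | intermediate
14 | ethyl (2E)-3-[3,5-bis(methoxymethoxy)phenyl]prop-2-enoate | CCOC(=O)/C=C/c1cc(OCOC)cc(OCOC)c1 | intermediate
15 | (2E)-3-[3,5-bis(methoxymethoxy)phenyl]prop-2-en-1-ol | OC/C=C/c1cc(OCOC)cc(OCOC)c1 | intermediate
16 | (2E)-3-[3,5-bis(methoxymethoxy)phenyl]prop-2-enyl methyl carbonate | COC(=O)OC/C=C/c1cc(OCOC)cc(OCOC)c1 | intermediate
17 | sodium 2-acetyl-4-geranyl-3,5-bis(methoxymethoxy)phenolate | CC(C)=CCC/C(C)=C/Cc1c(OCOC)cc([O-])c(C(C)=O)c1OCOC.[Na+] | intermediate (not isolated)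
18 | 1-{6-[(1S)-1-[3,5-bis(methoxymethoxy)phenyl]prop-2-enyloxy]-3-geranyl-2,4-bis(methoxymethoxy)phenyl}ethanone | CC(C)=CCC/C(C)=C/Cc1c(OCOC)cc(O[C@@H](C=C)c2cc(OCOC)cc(OCOC)c2)c(C(C)=O)c1OCOC | intermediate
19 | potassium enolate of 18 (potassium 1-arylethenolate) | CC(C)=CCC/C(C)=C/Cc1c(OCOC)cc(O[C@@H](C=C)c2cc(OCOC)cc(OCOC)c2)c(C(=C)[O-])c1OCOC.[K+] | intermediate (not isolated)
20 | tert-butyldimethylsilyl enol ether of 18 | CC(C)=CCC/C(C)=C/Cc1c(OCOC)cc(O[C@@H](C=C)c2cc(OCOC)cc(OCOC)c2)c(C(=C)O[Si](C)(C)C(C)(C)C)c1OCOC | intermediate
21 | (2S)-2-[3,5-bis(methoxymethoxy)phenyl]-4-(tert-butyldimethylsilyloxy)-6-geranyl-5,7-bis(methoxymethoxy)-2H-chromene | CC(C)=CCC/C(C)=C/Cc1c(OCOC)cc2c(c1OCOC)C(O[Si](C)(C)C(C)(C)C)=C[C@@H](c1cc(OCOC)cc(OCOC)c1)O2 | intermediate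
22 | (2S)-2-[3,5-bis(methoxymethoxy)phenyl]-6-geranyl-5,7-bis(methoxymethoxy)chroman-4-one | CC(C)=CCC/C(C)=C/Cc1c(OCOC)cc2c(c1OCOC)C(=O)C[C@@H](c1cc(OCOC)cc(OCOC)c1)O2 | intermediate (not isolated)
23 | schizolaenone C, (2S)-2-(3,5-dihydroxyphenyl)-6-geranyl-5,7-dihydroxychroman-4-one | CC(C)=CCC/C(C)=C/Cc1c(O)cc2c(c1O)C(=O)C[C@@H](c1cc(O)cc(O)c1)O2 | target

## Step count and least certain steps

Total: 15 steps. Longest linear sequence: 11 steps (steps 1–7 and 12–15 from phloroglucinol); the ring-B carbonate takes 4 steps (8–11).

**Step 12 (key step).** The sodium aryloxide is chelated to its ortho acetyl group and may attack the allyl–iridium complex slowly, so that attack by methoxide or catalyst decay competes. Because this aryloxide is a fairly good leaving group, the product may also be re-ionised, with drift toward the linear ether and loss of enantiomeric purity. Fallback: the carbonyl is taken out of the etherification. The route is left at carbinol 10 and carbonate 16: the monosodium phenolate of 10, which is electron-rich and not chelated, is etherified under the same iridium catalysis to the hydroxy ether F1, S at the allylic carbon and a mixture of epimers at the carbinol carbon. Dess–Martin periodinane with NaHCO3 in CH2Cl2 then oxidises F1 to ketone 18, where the route is rejoined.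

**Step 14.** The ruthenium alkylidene formed at the vinyl group may fail to engage the hindered, twisted enol ether, whose ring closure brings the C4 silyloxy group next to the C5 MOM ether. Dimerisation through the vinyl group, alkene migration into conjugation with O1 (which destroys C2) or thermal Claisen rearrangement of the aryl allyl ether could then take over. Fallback without metathesis, by Parham cyclisation: the route is left at phenol 8 and carbonate 16.
- NBS at −78 °C gives the ortho-bromophenol F2.
- The iridium etherification of step 12 with 16 gives the bromo ether F3.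
- 9-BBN followed by NaBO3 hydroborates only the monosubstituted alkene and gives the primary alcohol F4.
- TEMPO with PhI(OAc)2 in aqueous MeCN gives the carboxylic acid F5.
- n-BuLi (2.2 equiv) in THF at −100 → −78 °C deprotonates the acid and exchanges bromine for lithium; the aryllithium closes onto the carboxylate to give flavanone 22 after aqueous work-up, where the route is rejoined before the acid treatment of step 15.

**Step 15.** Protic acid may add the freed C5 or C7 phenol to the geranyl C2″=C3″ alkene (chroman formation) or hydrate the chain, and prolonged heating may open ring C to the chalcone with loss of enantiomeric purity. Fallback in two stages without protic acid in the acetal cleavage: the route is left at 21, which is hydrolysed with aqueous oxalic acid in THF to 22, now isolated. TMSOTf with 2,2′-bipyridyl in CH2Cl2 at 0 °C then exchanges the aromatic MOM ethers for silyl ethers through pyridinium acetal salts, giving the tetrakis(trimethylsilyl) ether F6, which is hydrolysed on aqueous work-up to 23.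

**Step 3.** Lithiation may be incomplete, and the allylic substitution may leak to the branched SN2′ isomer or scramble the alkene geometry. Fallback by cross-coupling: the route is left at 3, whose aryllithium 5 is quenched with iodine to the aryl iodide F7. Stille coupling of F7 with geranyltributylstannane A5 using Pd(PPh3)4 (zerovalent palladium) in DMF then gives 7, where the route is rejoined.

**Step 7 (with step 6).** The electron-rich ortho-hydroxybenzyl alcohol 10 may dehydrate to an ortho-quinone methide or a styrene during isolation, and the free phenol may be over-oxidised on MnO2. Fallback by directed metalation: the route is left at phenol 8. Ethyl vinyl ether and pyridinium p-toluenesulfonate give the 1-ethoxyethyl ether F8. n-BuLi lithiates one of the two equivalent remaining ring positions to the aryllithium F9, which is acylated with N-methoxy-N-methylacetamide to the protected acetophenone F10. Pyridinium p-toluenesulfonate in methanol at rt removes only the ethoxyethyl group and gives 11, where the route is rejoined.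

## Further compounds

F1 | step 12 | 1-{6-[(1S)-1-[3,5-bis(methoxymethoxy)phenyl]prop-2-enyloxy]-3-geranyl-2,4-bis(methoxymethoxy)phenyl}ethanol (epimers at the carbinol carbon) | CC(C)=CCC/C(C)=C/Cc1c(OCOC)cc(O[C@@H](C=C)c2cc(OCOC)cc(OCOC)c2)c(C(C)O)c1OCOC
F2 | step 14 | 2-bromo-4-geranyl-3,5-bis(methoxymethoxy)phenol | CC(C)=CCC/C(C)=C/Cc1c(OCOC)cc(O)c(Br)c1OCOC
F3 | step 14 | 2-bromo-1-[(1S)-1-[3,5-bis(methoxymethoxy)phenyl]prop-2-enyloxy]-4-geranyl-3,5-bis(methoxymethoxy)benzene | CC(C)=CCC/C(C)=C/Cc1c(OCOC)cc(O[C@@H](C=C)c2cc(OCOC)cc(OCOC)c2)c(Br)c1OCOC
F4 | step 14 | (3S)-3-[3,5-bis(methoxymethoxy)phenyl]-3-[2-bromo-4-geranyl-3,5-bis(methoxymethoxy)phenoxy]propan-1-ol | CC(C)=CCC/C(C)=C/Cc1c(OCOC)cc(O[C@@H](CCO)c2cc(OCOC)cc(OCOC)c2)c(Br)c1OCOC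
F5 | step 14 | (3S)-3-[3,5-bis(methoxymethoxy)phenyl]-3-[2-bromo-4-geranyl-3,5-bis(methoxymethoxy)phenoxy]propanoic acid | CC(C)=CCC/C(C)=C/Cc1c(OCOC)cc(O[C@@H](CC(=O)O)c2cc(OCOC)cc(OCOC)c2)c(Br)c1OCOC
F6 | step 15 | (2S)-2-[3,5-bis(trimethylsilyloxy)phenyl]-6-geranyl-5,7-bis(trimethylsilyloxy)chroman-4-one | CC(C)=CCC/C(C)=C/Cc1c(O[Si](C)(C)C)cc2c(c1O[Si](C)(C)C)C(=O)C[C@@H](c1cc(O[Si](C)(C)C)cc(O[Si](C)(C)C)c1)O2
F7 | step 3 | [4-iodo-3,5-bis(methoxymethoxy)phenoxy]tri(propan-2-yl)silane | COCOc1cc(O[Si](C(C)C)(C(C)C)C(C)C)cc(OCOC)c1I
F8 | step 7 | 5-(1-ethoxyethoxy)-2-geranyl-1,3-bis(methoxymethoxy)benzene (racemic acetal) | CC(C)=CCC/C(C)=C/Cc1c(OCOC)cc(OC(C)OCC)cc1OCOC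
F9 | step 7 | [6-(1-ethoxyethoxy)-3-geranyl-2,4-bis(methoxymethoxy)phenyl]lithium | CC(C)=CCC/C(C)=C/Cc1c(OCOC)cc(OC(C)OCC)c([Li])c1OCOC
F10 | step 7 | 1-[6-(1-ethoxyethoxy)-3-geranyl-2,4-bis(methoxymethoxy)phenyl]ethanone | CC(C)=CCC/C(C)=C/Cc1c(OCOC)cc(OC(C)OCC)c(C(C)=O)c1OCOC
A1 | alternative 1 | (2S)-3′,5′-bis-MOM schizolaenone C | CC(C)=CCC/C(C)=C/Cc1c(O)cc2c(c1O)C(=O)C[C@@H](c1cc(OCOC)cc(OCOC)c1)O2
A2 | alternative 1 | methyl (4E)-2-{2-[(2S)-2-[3,5-bis(methoxymethoxy)phenyl]-4-oxo-2,3-dihydro-4H-pyran-6-yl]acetyl}-5,9-dimethyldeca-4,8-dienoate | COC(=O)C(C/C=C(\C)CCC=C(C)C)C(=O)CC1=CC(=O)C[C@@H](c2cc(OCOC)cc(OCOC)c2)O1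
A3 | alternative 2 | (2S)-schizolaenone C 7,3′,5′-triacetate | CC(C)=CCC/C(C)=C/Cc1c(OC(C)=O)cc2c(c1O)C(=O)C[C@@H](c1cc(OC(C)=O)cc(OC(C)=O)c1)O2
A4 | alternative 2 | (2S)-7-acetoxy-2-(3,5-diacetoxyphenyl)-5-hydroxy-6-iodochroman-4-one | CC(=O)Oc1cc2c(c(O)c1I)C(=O)C[C@@H](c1cc(OC(C)=O)cc(OC(C)=O)c1)O2
A5 | alternative 2 | geranyltributylstannane | CC(C)=CCC/C(C)=C/C[Sn](CCCC)(CCCC)CCCC
A6 | alternative 3 | (2S)-2-[3,5-bis(methoxymethoxy)phenyl]-4-(tert-butyldimethylsilyloxy)-6-geranyl-5,7-bis(methoxymethoxy)chroman (C4 epimers) | CC(C)=CCC/C(C)=C/Cc1c(OCOC)cc2c(c1OCOC)C(O[Si](C)(C)C(C)(C)C)C[C@@H](c1cc(OCOC)cc(OCOC)c1)O2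
A7 | alternative 3 | 2-{(3S)-3-[3,5-bis(methoxymethoxy)phenyl]-1-(tert-butyldimethylsilyloxy)-3-hydroxypropyl}-4-geranyl-3,5-bis(methoxymethoxy)phenyl trifluoromethanesulfonate (C1 epimers of the propyl chain) | CC(C)=CCC/C(C)=C/Cc1c(OCOC)cc(OS(=O)(=O)C(F)(F)F)c(c1OCOC)C(O[Si](C)(C)C(C)(C)C)C[C@H](O)c1cc(OCOC)cc(OCOC)c1
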